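The route rests on reading the ring A ester carbon (on C1) and the ring B phenol oxygen (on C6'), both ortho to the benzophenone carbonyl, as the remains of a second carbonyl bridge, C10 of an anthraquinone. One Baeyer–Villiger oxygen insertion into the C10–C4a bond forms that aryl C–O bond and enlarges the central ring to a seven-membered lactone; methanolysis then frees ester and phenol together. The step exploits the contrast between C10 (peri H4 and H5, no conjugated donor) and C9 (chelated by 1-OH, crowded by 8-OMe). The precursor is questin carrying an acetate on O6 and a free 1-OH, built by two chlorine-directed Diels–Alder reactions.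

Key step: step 7

Remark on the chemistry: the double-bond geometry of the silyl ketene acetal and the configuration of the mixed acetal carbon in the first cycloadduct are left open, because both are erased on aromatisation. All sp3 intermediates are racemic, and the target is achiral.

Step 1
Reactants: 1 methyl 3-methylbut-2-enoate
Product: 2 1-methoxy-3-methyl-1-(trimethylsilyloxy)buta-1,3-diene
Conditions: LiN(iPr)2, THF, −78 °C; then Me3SiCl, −78 °C to rt
Reagents that add atoms: chlorotrimethylsilane, C[Si](C)(C)Cl
Why: Kinetic gamma-deprotonation of the unsaturated ester gives the extended lithium dienolate, which the chlorosilane traps on oxygen (silyl ketene acetal formation).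

Step 2
Reactants: 2 1-methoxy-3-methyl-1-(trimethylsilyloxy)buta-1,3-diene, 3 2,6-dichloro-1,4-benzoquinone
Product: 5 3-chloro-5-hydroxy-7-methyl-1,4-naphthoquinone, via cis-fused cycloadduct 4 (not isolated)
Conditions: CH2Cl2, −30 °C to rt; then 1 M aq. HCl, THF, rt
Reagents that add atoms: none
Why: In this regioselective Diels–Alder reaction the nucleophilic CH2 terminus of 2 bonds to the unsubstituted carbon of one chloroalkene of 3, so the acetal carbon ends next to the chlorine-flanked carbonyl, and the suprafacially formed cis adduct loses its stereocentres when HCl and methanol are eliminated and the silyl ether is hydrolysed, which aromatises the new ring without an oxidant.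

Step 3
Reactants: 6 1,1-dimethoxyethene
Product: 7 4,4-dimethoxybut-3-en-2-one
Conditions: AcCl (1 equiv), 6 (2.2 equiv), Et2O, 0 °C to reflux
Reagents that add atoms: acetyl chloride, CC(=O)Cl
Why: This is C-acylation of an electron-rich ketene acetal by an acid chloride, with the second equivalent of 6 taking up the HCl so that the dialkoxycarbenium intermediate loses a proton and is not demethylated.

Step 4
Reactants: 7 4,4-dimethoxybut-3-en-2-one
Product: 8 1,1-dimethoxy-3-(trimethylsilyloxy)buta-1,3-diene
Conditions: Me3SiCl, Et3N, ZnCl2 (cat.), toluene, 40 °C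
Reagents that add atoms: chlorotrimethylsilane, C[Si](C)(C)Cl
Why: Soft enolisation of the methyl ketone and O-silylation is the standard way to make 2-silyloxydienes from beta-alkoxy enones.

Step 5
Reactants: 5 3-chloro-5-hydroxy-7-methyl-1,4-naphthoquinone, 8 1,1-dimethoxy-3-(trimethylsilyloxy)buta-1,3-diene
Product: 10 questin (1,6-dihydroxy-8-methoxy-3-methylanthraquinone), via cis-fused cycloadduct 9 (not isolated)
Conditions: 8 (1.5–2 equiv), toluene, rt to 80 °C; then 1 M aq. HCl, THF, rt
Reagents that add atoms: none
Why: In this second chlorine-directed Diels–Alder reaction the C3 chlorine and the hydrogen-bond-activated C4 carbonyl of 5 both steer the CH2 terminus of 8 to C2, so the dimethyl acetal carbon becomes C8 beside C9, and the transient cis ring-fusion stereocentres vanish on loss of HCl and one methanol and on desilylation.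

Step 6
Reactants: 10 questin
Product: 11 questin 6-acetate (6-acetoxy-1-hydroxy-8-methoxy-3-methylanthraquinone)
Conditions: Ac2O (1.05 equiv), pyridine, CH2Cl2, 0 °C
Reagents that add atoms: acetic anhydride, CC(=O)OC(C)=O
Why: This is chemoselective O-acylation, because the 6-OH is free and acidic whereas the 1-OH is locked in a hydrogen bond to the C9 carbonyl and should not acylate at 0 °C with one equivalent of anhydride.

Step 7
Reactants: 11 questin 6-acetate
Product: 13 8-acetoxy-1-hydroxy-10-methoxy-3-methyldibenzo[b,e]oxepine-6,11-dione, via C10 Criegee adduct 12 (not isolated)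
Conditions: CF3CO3H [preformed from (CF3CO)2O and urea·H2O2, peroxide in slight excess], CH2Cl2, 0 °C to 40 °C
Reagents that add atoms: trifluoroperacetic acid, OOC(=O)C(F)(F)F
Why: Proposed new method: the peracid adds to the acid-activated C10 carbonyl to give the tetrahedral Criegee adduct 12, and C4a then shifts from C10 to the inner peroxide oxygen while trifluoroacetate departs, which is the Baeyer–Villiger mechanism. The closest known reaction types are the peracid conversion of benzophenones into aryl benzoates and the ring enlargement of fluorenones to dibenzopyranones, whereas regioselective cleavage of a hydroxyanthraquinone is so far the work of an oxygenase only. The seven-membered lactone ring is closed by ring enlargement, that is by a 1,2-aryl shift inside the six-membered central ring and not by a cyclisation, and no stereocentre is formed because the sp3 carbon of 12 returns to sp2. The first selectivity needed is between the two carbonyls: C10 has only H4 and H5 as peri neighbours and no oxygen donor in conjugation, while C9 is a chelated vinylogous acid that takes up donation from O1, O6 and O8 and is crowded by the 8-OMe, and for this reason the 1-OH is deliberately left unprotected. The second is between the two migrating carbons: C4a and C10a are meta to every substituent of their rings, so only inductive effects count, and OH plus CH3 on ring B (sigma-meta sum close to zero) against OMe plus OAc on ring A (sum close to +0.5) should make C4a the better migrator. Peroxide is kept in slight excess over the anhydride so that no free anhydride can acylate the 1-OH and cancel this bias.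

Step 8
Reactants: 13 8-acetoxy-1-hydroxy-10-methoxy-3-methyldibenzo[b,e]oxepine-6,11-dione
Product: 14 sulochrin (methyl 2-(2,6-dihydroxy-4-methylbenzoyl)-5-hydroxy-3-methoxybenzoate)
Conditions: NaOMe (4 equiv), MeOH, 0 °C to rt; then 1 M aq. HCl
Reagents that add atoms: sodium methoxide, C[O-].[Na+]
Why: In this transesterification methoxide attacks both aryl esters, so the lactone opens to the ring A methyl ester and the ring B phenoxide and the acetate leaves as methyl acetate, while the doubly ortho-substituted diaryl ketone is too hindered to react.

Step 9
Reactants: 14 sulochrin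
Product: 15 monochlorosulochrin (methyl 2-(3-chloro-2,6-dihydroxy-4-methylbenzoyl)-5-hydroxy-3-methoxybenzoate)
Conditions: N-chlorosuccinimide (1.0 equiv, slow addition), MeCN, 0 °C to rt
Reagents that add atoms: N-chlorosuccinimide, O=C1CCC(=O)N1Cl
Why: In this electrophilic aromatic chlorination C3' and C5' of ring B are equivalent by symmetry, each ortho to one OH, para to the other, ortho to the methyl and meta to the only acceptor, whereas the open positions of ring A are conjugated with the ester, so one equivalent of reagent should give the single ring B monochloride, whose chlorine slows a second substitution.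

Compound list
1 | methyl 3-methylbut-2-enoate | COC(=O)C=C(C)C | starting material
2 | 1-methoxy-3-methyl-1-(trimethylsilyloxy)buta-1,3-diene | COC(O[Si](C)(C)C)=CC(C)=C | intermediate
3 | 2,6-dichloro-1,4-benzoquinone | O=C1C=C(Cl)C(=O)C(Cl)=C1 | starting material
4 | cis-fused cycloadduct of 2 and 3 (racemic, mixed acetal carbon undefined) | O=C1C=C(Cl)C(=O)[C@@]2(Cl)[C@@H]1CC(C)=CC2(OC)O[Si](C)(C)C | intermediate
5 | 3-chloro-5-hydroxy-7-methyl-1,4-naphthoquinone | Cc1cc(O)c2C(=O)C(Cl)=CC(=O)c2c1 | intermediate
6 | 1,1-dimethoxyethene | C=C(OC)OC | starting material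
7 | 4,4-dimethoxybut-3-en-2-one | CC(=O)C=C(OC)OC | intermediate
8 | 1,1-dimethoxy-3-(trimethylsilyloxy)buta-1,3-diene | C=C(O[Si](C)(C)C)C=C(OC)OC | intermediate
9 | cis-fused cycloadduct of 5 and 8 (racemic) | Cc1cc(O)c2C(=O)[C@@]3(Cl)[C@H](CC(O[Si](C)(C)C)=CC3(OC)OC)C(=O)c2c1 | intermediate
10 | questin (1,6-dihydroxy-8-methoxy-3-methylanthraquinone) | COc1cc(O)cc2C(=O)c3cc(C)cc(O)c3C(=O)c12 | intermediate
11 | questin 6-acetate (6-acetoxy-1-hydroxy-8-methoxy-3-methylanthraquinone) | COc1cc(OC(C)=O)cc2C(=O)c3cc(C)cc(O)c3C(=O)c12 | intermediate
12 | C10 Criegee adduct (10-hydroxy-10-trifluoroacetylperoxy anthrone, racemic) | COc1cc(OC(C)=O)cc2c1C(=O)c1c(O)cc(C)cc1C2(O)OOC(=O)C(F)(F)F | intermediate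
13 | 8-acetoxy-1-hydroxy-10-methoxy-3-methyldibenzo[b,e]oxepine-6,11-dione | COc1cc(OC(C)=O)cc2C(=O)Oc3cc(C)cc(O)c3C(=O)c12 | intermediate
14 | sulochrin | COC(=O)c1cc(O)cc(OC)c1C(=O)c1c(O)cc(C)cc1O | intermediate
15 | monochlorosulochrin | COC(=O)c1cc(O)cc(OC)c1C(=O)c1c(O)cc(C)c(Cl)c1O | target

Total step count: 9. Longest linear sequence: 7 steps (steps 1, 2, 5, 6, 7, 8, 9 from 1). The branch from 6 through steps 3 and 4 is equally long.

Steps most likely to fail

1. Step 7. Several processes could defeat it:
- Oxygen insertion may stall, because both candidate migrating carbons are electron-poor.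
- C10a may migrate in competition with C4a.
- The peracid may add at C9, followed by a fast shift of a donor-substituted carbon.
- Ring B may be hydroxylated electrophilically.
- The acetate may be lost by perhydrolysis.

Fallback (known chemistry, sets out from diene 8 and returns at sulochrin 14): ring A is built onto a preformed aroyl alkyne instead of being released from an anthraquinone. Commercial 2,6-dihydroxy-4-methylbenzaldehyde is benzylated (BnBr, K2CO3, DMF) to 2,6-bis(benzyloxy)-4-methylbenzaldehyde F1. Lithiated methyl propiolate (LiN(iPr)2, THF, −78 °C) adds to give racemic methyl 4-[2,6-bis(benzyloxy)-4-methylphenyl]-4-hydroxybut-2-ynoate F2. Oxidation with MnO2 in CH2Cl2 gives methyl 4-[2,6-bis(benzyloxy)-4-methylphenyl]-4-oxobut-2-ynoate F3. A Diels–Alder reaction with 8 (toluene, rt to 80 °C) follows, in which the CH2 terminus of 8 bonds to the alkyne carbon beta to the stronger acceptor, the ketone. It should give the cyclohexa-1,4-diene cycloadduct F4, which loses methanol and is desilylated on acidic work-up to 2',6'-di-O-benzylsulochrin F5. Hydrogenolysis (H2, Pd/C, EtOAc) then gives 14.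

2. Step 9. Three processes could interfere:
- A second chlorination at the remaining ring B position.
- Competing attack on ring A.
- Oxidative dearomatising coupling between the two phenolic rings.

Fallback (sets out from lactone 13 and returns at target 15): the chlorine is introduced before the lactone is opened. At that stage ring A is deactivated by its acetate and two acyl groups. Ring B carries only one free phenol, and the tied-up oxygen rules out phenol coupling. N-Chlorosuccinimide with catalytic CF3CO2H in MeCN should chlorinate ortho or para to the 1-OH. This gives 8-acetoxy-2-chloro-1-hydroxy-10-methoxy-3-methyldibenzo[b,e]oxepine-6,11-dione F6 and 8-acetoxy-4-chloro-1-hydroxy-10-methoxy-3-methyldibenzo[b,e]oxepine-6,11-dione F7. The mixture needs no separation, because NaOMe in MeOH (as in step 8) opens both to a ring B in which the two positions are equivalent, so both converge on 15.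

3. Step 5. Two processes could interfere:
- The acid-sensitive diene may be hydrolysed or protonated by the liberated HCl before it reacts with the only moderately reactive chloronaphthoquinone.
- The peri methyl ether may be cleaved by acid during aromatisation.

Fallback (sets out from quinone 3 and returns at questin 10): the order of the two cycloadditions is reversed, so that the fragile diene meets the far more reactive benzoquinone at low temperature. Compounds 3 and 8 (THF, −30 °C to rt) give the cis-fused bicyclic cycloadduct F8. Loss of HCl and methanol and desilylation turn it into 3-chloro-7-hydroxy-5-methoxy-1,4-naphthoquinone F9. The sturdier diene 2 (excess, CH2Cl2, rt) then adds under control of the C3 chlorine to give the cis-fused tricyclic cycloadduct F10. The same eliminations and acidic work-up convert F10 into 10.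

Further compounds
F1 | step 7 | 2,6-bis(benzyloxy)-4-methylbenzaldehyde | Cc1cc(OCc2ccccc2)c(C=O)c(OCc2ccccc2)c1
F2 | step 7 | methyl 4-[2,6-bis(benzyloxy)-4-methylphenyl]-4-hydroxybut-2-ynoate (racemic) | COC(=O)C#CC(O)c1c(OCc2ccccc2)cc(C)cc1OCc1ccccc1
F3 | step 7 | methyl 4-[2,6-bis(benzyloxy)-4-methylphenyl]-4-oxobut-2-ynoate | COC(=O)C#CC(=O)c1c(OCc2ccccc2)cc(C)cc1OCc1ccccc1
F4 | step 7 | methyl 2-[2,6-bis(benzyloxy)-4-methylbenzoyl]-3,3-dimethoxy-5-(trimethylsilyloxy)cyclohexa-1,4-diene-1-carboxylate | COC(=O)C1=C(C(=O)c2c(OCc3ccccc3)cc(C)cc2OCc2ccccc2)C(OC)(OC)C=C(O[Si](C)(C)C)C1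
F5 | step 7 | 2',6'-di-O-benzylsulochrin | COC(=O)c1cc(O)cc(OC)c1C(=O)c1c(OCc2ccccc2)cc(C)cc1OCc1ccccc1
F6 | step 9 | 8-acetoxy-2-chloro-1-hydroxy-10-methoxy-3-methyldibenzo[b,e]oxepine-6,11-dione | COc1cc(OC(C)=O)cc2C(=O)Oc3cc(C)c(Cl)c(O)c3C(=O)c12
F7 | step 9 | 8-acetoxy-4-chloro-1-hydroxy-10-methoxy-3-methyldibenzo[b,e]oxepine-6,11-dione | COc1cc(OC(C)=O)cc2C(=O)Oc3c(Cl)c(C)cc(O)c3C(=O)c12
F8 | step 5 | cis-fused bicyclic cycloadduct of 3 and 8 (racemic) | O=C1C=C(Cl)C(=O)[C@@]2(Cl)[C@@H]1CC(O[Si](C)(C)C)=CC2(OC)OC
F9 | step 5 | 3-chloro-7-hydroxy-5-methoxy-1,4-naphthoquinone | COc1cc(O)cc2C(=O)C=C(Cl)C(=O)c12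
F10 | step 5 | cis-fused tricyclic cycloadduct of F9 and 2 (racemic, mixed acetal carbon undefined) | COc1cc(O)cc2C(=O)[C@H]3CC(C)=CC(OC)(O[Si](C)(C)C)[C@@]3(Cl)C(=O)c12
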